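If the target curves of the west and east runs were still steepening up to 20.0 h, those runs would be gathering speed at their end. So I turned the question round and asked what the earlier runs would have to show for that.

| setting | west | east | flask |
|---|---|---|---|
| starting material | 0.020 M | 0.020 M | 0.020 M |
| reagent in the second phase | 0.040 M | 0.040 M | 0.0400 M |
| protic impurity | 8.4 mM | 13 mM | 6.00 mM |
| remark | run made earlier | run made earlier |  |
| time |  |  | 20 h |
| volume of the second phase over the first |  |  | 2.0 |

| west: time / h | west: target / % | east: time / h | east: target / % |
|---|---|---|---|
| 1.50 | 0.6 | 1.33 | 0.3 |
| 2.50 | 1.6 | 4.00 | 1.4 |
| 4.00 | 3.3 | 8.00 | 4.5 |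
| 8.00 | 6.5 | 10.0 | 5.3 |
| 12.0 | 8.9 | 15.0 | 7.8 |
| 20.0 | 13.3 | 20.0 | 9.5 |

(readings scatter by 0.5 percentage points)

- in the second phase: reagent in the second phase; everything else is in the first
- charges count per volume of the first phase; a concentration in a rate is the amount of a species over the volume of its own phase; every rate counts per litre of the first phase
- the earlier runs hold the two phases in the same ratio of volumes as the flask asked about

- green: doubling the amount of reagent in the second phase, all else as stated
- grey: doubling the transfer coefficient of the reagent in the second phase, all else as stated

* the target standing at 20 h, as a percentage of the starting material charged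
* the change that raises the amount of target at 20 h, in percent of the starting material charged most ("none" if none brings more than 2 percentage points) (green / grey / none)
* amount of target at 20 h, in percent of the starting material charged, after grey

The west run gave 0.708 and the east run 0.538 for what I call the slowing ratio, the slope of the target from 8.00 h to 20.0 h divided by its slope from 4.00 h to 8.00 h. A steepening curve needs a ratio above one. For a ratio of one, the west reading at 20.0 h would have had to stand at 16.1 %, but it stood at 13.3 %, lower by 5.60 times the scatter of a reading.

The flask has the same reagent charge as these runs, and its [protic impurity] of 6.00 mM is lower than the 8.4 mM of the west run. Both ratios lay below one, so both runs gained target more slowly in the late stretch than in the early one, though the ratio does not tell whether reagent or starting material stood behind that. I committed to green as a judgement, which the ratio does not prove.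

The forecast gave 16 %, 19.5 % after grey, and green as the best change, holding that “Faster transfer only shortens the lag”.

The flask gave 15.8 %; green added 8.3 percentage points, and grey added 2.2 points, reaching 18.0 %. At 20.0 h, reagent in the reaction phase was being made at 0.887 times the rate at which it was used up.

    reagent in the reaction phase ⇌ reagent in the second phase, rate k1*([reagent in the reaction phase] - [reagent in the second phase]/K1) per volume of the first phase (partition coefficient = 2.30, kL = 0.00341 min⁻¹)
    starting material + reagent in the reaction phase → target (k = 0.0531 M⁻¹ min⁻¹)
    reagent in the reaction phase + target → over-reacted product (k = 0.0333 M⁻¹ min⁻¹)
    starting material + protic impurity → quenched substrate (k = 0.370 M⁻¹ min⁻¹)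
    2 reagent in the reaction phase → homo dimer (k = 0.0626 M⁻¹ min⁻¹)

Taken over 5.00 h, 10.0 h and 20 h, the slowing ratio of this flask was 0.808, also below one, beside 0.708 in the west run.

For the same flask read at 3.0 d, I took the slope from 20 h to 40.0 h, multiplied it by 0.708 and ran it on from 24.9 % at 40.0 h, which gave 35.2 %. The computed value was 30.6 %, lower than that reckoning, and its own ratio was 0.393.

The data stem from a simulated flask for substances that don't exist; noise was put on by code.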